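The retrosynthesis cuts first the C3–O3 bond of the catechol (back to C3–H of an alkyl salicylate), then the acyl C–O bond of the ester, and last the C12′–C13′ bond of the 16-methylheptadecyl chain.
Enabling feature: O3 sits on C3, ortho to the phenol oxygen O2 on C2. The other ortho neighbour of C2 is C1, which already carries the ester carbon, so a directing group hung on O2 finds a single C–H bond, much as plants hydroxylate salicylate to 2,3-dihydroxybenzoate.
Forward, the chain is joined first (C6 Grignard reagent plus C12 bromo alcohol), the C18 alcohol is loaded onto salicylate by transesterification, and O2 is capped with a di-tert-butylsilanol.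
Palladium then makes C3–O3 and closes the only ring built in the route, a temporary five-membered 1,3,2-dioxasilole (O2, Si, O3, C3, C2) fused to the benzene ring. Fluoride opens it again to the free catechol.
Stereochemistry: the target has no stereocentre and no stereogenic double bond, so nothing has to be set or preserved.

Key step: step 4

Remark on numbering: on the arene, C1 bears the ester carbon and C2 and C3 bear O2 and O3. Primed numbers count the alkyl chain from the ester oxygen.

Step 1
Reactants: 1 1-bromo-4-methylpentane; 2 12-bromododecan-1-ol
Product: 4 16-methylheptadecan-1-ol, via 4-methylpentylmagnesium bromide 3 (not isolated)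
Conditions: 1 (3 equiv), Mg turnings, THF, 40 °C; then 2, Li2CuCl4 (5 mol %), THF, −20 °C → rt; aq NH4Cl
Reagents that add atoms: none
Why: This is a Li2CuCl4-catalysed alkyl–alkyl Grignard cross-coupling (Kochi coupling) of two primary partners, in which the first equivalent of 3 only deprotonates the hydroxyl of 2 and the resulting magnesium alkoxide is inert, a tactic in routine use for iso-branched fatty alcohols.

Step 2
Reactants: 4 16-methylheptadecan-1-ol; 5 methyl salicylate (methyl 2-hydroxybenzoate)
Product: 6 16-methylheptadecyl 2-hydroxybenzoate
Conditions: 5 (4 equiv, also the solvent), Bu2SnO (5 mol %), 150 °C, slow N2 stream to carry off MeOH; surplus 5 distilled off in vacuo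
Reagents that add atoms: none
Why: Tin-catalysed transesterification is an equilibrium that surplus 5 and removal of methanol pull toward the primary long-chain ester, and the free phenol needs no protection, as in the technical preparation of higher alkyl salicylates.

Step 3
Reactants: 6 16-methylheptadecyl 2-hydroxybenzoate; 7 di-tert-butylsilyl bis(trifluoromethanesulfonate)
Product: 9 16-methylheptadecyl 2-{[di-tert-butyl(hydroxy)silyl]oxy}benzoate, via silyl triflate 8 (not isolated)
Conditions: 6 added slowly to 7 (1.2 equiv), 2,6-lutidine (3 equiv), CH2Cl2, 0 °C → rt; then sat aq NaHCO3, THF, rt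
Reagents that add atoms: di-tert-butylsilyl bis(trifluoromethanesulfonate) 7, CC(C)(C)[Si](OS(=O)(=O)C(F)(F)F)(OS(=O)(=O)C(F)(F)F)C(C)(C)C; water, O
Why: In this O-silylation with a silyl triflate followed by hydrolysis of the second Si–OTf bond, the bis(triflate) is electrophilic enough for the hydrogen-bonded and flanked O2, the two tert-butyl groups keep a second aryloxide out, and water displaces triflate far faster than aryloxide to leave a silanol too hindered to condense to a disiloxane.

Step 4
Reactants: 9 16-methylheptadecyl 2-{[di-tert-butyl(hydroxy)silyl]oxy}benzoate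
Product: 11 16-methylheptadecyl 2,2-di-tert-butyl-1,3,2-benzodioxasilole-4-carboxylate, via C3 aryl acetate 10 (not isolated)
Conditions: Pd(OPiv)2 (10 mol %), PhI(OAc)2 (2 equiv), PhMe (0.05 M), 100 °C
Reagents that add atoms: (diacetoxyiodo)benzene, CC(=O)OI(OC(C)=O)c1ccccc1
Why: Exchange of one pivalate on divalent palladium for the Si–OH group places the metal next to C3–H, which is cleaved with the help of the remaining pivalate (concerted metalation–deprotonation) to give a palladacycle of six members: Pd, silanol O, Si, O2, C2 and C3. Two-electron oxidation by PhI(OAc)2 leads to an aryl acetate complex of tetravalent palladium, from which C–O reductive elimination releases aryl acetate 10 and returns divalent palladium, so O3 is an acetate oxygen of the oxidant. Promoted by the acetic acid released, 10 cyclises: O3 becomes bonded to silicon in a 5-exo attack at the tetrahedral silicon centre, the former silanol oxygen departs within acetic acid, and the 1,3,2-dioxasilole ring (O2, Si, O3, C3, C2) so formed hides the catechol from the oxidant. The closest known reaction type is this very one, the silanol-directed palladium-catalysed ortho C–H acetoxylation and cyclisation of phenoxysilanols, which has been shown on electron-poor phenols. No stereocentre is formed. Site selectivity for C3 over C4, C5 and C6 is required and is built into 9, because the O2–Si–O leash is too short for anything but a position ortho to O2, the other such position (C1) is fully substituted, the ester is too weak a ligand to draw palladium to C6, and its bulk should turn the silanol toward C3.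

Step 5
Reactants: 11 16-methylheptadecyl 2,2-di-tert-butyl-1,3,2-benzodioxasilole-4-carboxylate
Product: 12 gentiside D (16-methylheptadecyl 2,3-dihydroxybenzoate)
Conditions: Bu4NF (TBAF, 2.5 equiv), AcOH (3 equiv), THF, 0 °C, Ar; degassed, slightly acidic work-up
Reagents that add atoms: none
Why: In this fluoride-mediated desilylation the strained bis(aryloxy)silane is attacked twice by fluoride while acetic acid protonates both aryloxides at once, which keeps the medium non-basic so that the ester stays intact and the catechol is not oxidised by air.

Compound list
1 | 1-bromo-4-methylpentane | CC(C)CCCBr | starting material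
2 | 12-bromododecan-1-ol | OCCCCCCCCCCCCBr | starting material
3 | 4-methylpentylmagnesium bromide | CC(C)CCC[Mg]Br | intermediate
4 | 16-methylheptadecan-1-ol | CC(C)CCCCCCCCCCCCCCCO | intermediate
5 | methyl salicylate | COC(=O)c1ccccc1O | starting material
6 | 16-methylheptadecyl 2-hydroxybenzoate | CC(C)CCCCCCCCCCCCCCCOC(=O)c1ccccc1O | intermediate
7 | di-tert-butylsilyl bis(trifluoromethanesulfonate) | CC(C)(C)[Si](OS(=O)(=O)C(F)(F)F)(OS(=O)(=O)C(F)(F)F)C(C)(C)C | starting material
8 | 16-methylheptadecyl 2-{[di-tert-butyl(trifluoromethanesulfonyloxy)silyl]oxy}benzoate | CC(C)CCCCCCCCCCCCCCCOC(=O)c1ccccc1O[Si](OS(=O)(=O)C(F)(F)F)(C(C)(C)C)C(C)(C)C | intermediate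
9 | 16-methylheptadecyl 2-{[di-tert-butyl(hydroxy)silyl]oxy}benzoate | CC(C)CCCCCCCCCCCCCCCOC(=O)c1ccccc1O[Si](O)(C(C)(C)C)C(C)(C)C | intermediate
10 | 16-methylheptadecyl 3-acetoxy-2-{[di-tert-butyl(hydroxy)silyl]oxy}benzoate | CC(C)CCCCCCCCCCCCCCCOC(=O)c1cccc(OC(C)=O)c1O[Si](O)(C(C)(C)C)C(C)(C)C | intermediate
11 | 16-methylheptadecyl 2,2-di-tert-butyl-1,3,2-benzodioxasilole-4-carboxylate | CC(C)CCCCCCCCCCCCCCCOC(=O)c1cccc2O[Si](C(C)(C)C)(C(C)(C)C)Oc12 | intermediate
12 | gentiside D, 16-methylheptadecyl 2,3-dihydroxybenzoate | CC(C)CCCCCCCCCCCCCCCOC(=O)c1cccc(O)c1O | target

Total step count: 5. Longest linear sequence: 5 steps (1 or 2 → 4 → 6 → 9 → 11 → 12).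

Steps most likely to fail

Step 4. Palladation at C3–H may be too slow. The ring is electron-poor, and the silanol can be tied up by hydrogen bonding to the neighbouring ester carbonyl. The silanol may even attack that carbonyl with loss of the chain alcohol, so that the catalyst decays to palladium black before it turns over. The fallback sets out from 6 and returns at 12, and it brings the C3 oxygen in through a carbon substituent instead of through C–H palladation. Magnesium-mediated ortho-formylation of 6 (Casnati–Skattebøl conditions: MgCl2, Et3N, paraformaldehyde, THF, reflux) can only strike the free ortho position C3 and should give 16-methylheptadecyl 3-formyl-2-hydroxybenzoate F1. Dakin oxidation (30% H2O2, aq NaHCO3, THF, rt, Ar) should then pass through 16-methylheptadecyl 3-(formyloxy)-2-hydroxybenzoate F2, whose formate is hydrolysed in the same flask to give 12.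

Step 3. At the silyl triflate stage the ester carbonyl may add to the very electrophilic silicon, which opens the way to dealkylation or to hydrolytic loss of the ester. The hydrogen-bonded phenol may also silylate incompletely. The fallback sets out from 6 and returns at 9. It introduces silicon at the hydrosilane level, which is not Lewis acidic, and raises it to the silanol afterwards. Di-tert-butylchlorosilane (imidazole, DMAP, DMF, 60 °C) should give 16-methylheptadecyl 2-[(di-tert-butylsilyl)oxy]benzoate F3. NBS (CH2Cl2, 0 °C) should turn Si–H into Si–Br and give 16-methylheptadecyl 2-{[bromo(di-tert-butyl)silyl]oxy}benzoate F4, and hydrolysis with aq NaHCO3 in THF should give 9.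

Step 1. Homocoupling of the Grignard reagent, and reduction or elimination of the bromide, may compete with cross-coupling and leave long-chain alcohols that are hard to separate from 4. The fallback sets out from 2 and returns at 4, and it joins the chain through a C=C bond that is then saturated. Heating 2 with PPh3 (MeCN, reflux) should give (12-hydroxydodecyl)triphenylphosphonium bromide F5. Double deprotonation with NaN(SiMe3)2 (2.1 equiv, THF, −78 °C) and Wittig olefination of commercial 4-methylpentanal should give mainly (Z)-16-methylheptadec-12-en-1-ol F6, whose geometry is of no consequence. Hydrogenation (H2, Pd/C, EtOAc) should give 4.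

Further compounds
F1 | step 4 | 16-methylheptadecyl 3-formyl-2-hydroxybenzoate | CC(C)CCCCCCCCCCCCCCCOC(=O)c1cccc(C=O)c1O
F2 | step 4 | 16-methylheptadecyl 3-(formyloxy)-2-hydroxybenzoate | CC(C)CCCCCCCCCCCCCCCOC(=O)c1cccc(OC=O)c1O
F3 | step 3 | 16-methylheptadecyl 2-[(di-tert-butylsilyl)oxy]benzoate | CC(C)CCCCCCCCCCCCCCCOC(=O)c1ccccc1O[SiH](C(C)(C)C)C(C)(C)C
F4 | step 3 | 16-methylheptadecyl 2-{[bromo(di-tert-butyl)silyl]oxy}benzoate | CC(C)CCCCCCCCCCCCCCCOC(=O)c1ccccc1O[Si](Br)(C(C)(C)C)C(C)(C)C
F5 | step 1 | (12-hydroxydodecyl)triphenylphosphonium bromide | OCCCCCCCCCCCC[P+](c1ccccc1)(c1ccccc1)c1ccccc1.[Br-]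
F6 | step 1 | (Z)-16-methylheptadec-12-en-1-ol | CC(C)CC/C=C\CCCCCCCCCCCO
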